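**Plan**

- The retrosynthesis cuts C4a–C5 and C8–C8a of the naphthazarin. Ring A (C4a, C5, C6, C7, C8, C8a) carries only OH at C5 and C8 and H at C6 and C7, so C5–C8 map onto a symmetric 1,4-bis(silyloxy)cyclohexa-1,3-diene and C4a=C8a onto a benzoquinone double bond; the diene's CH2–CH2 unit is later expelled as ethylene.
- A bromine on the future C4a makes that quinone double bond the dienophile and lets loss of HBr, not a hydroquinone, restore the quinone level before ethylene extrusion.
- The side chain is cut at the ester C–O bond, at the C3'=C4' alkene (cross-metathesis) and at C1'–C2' (allylboration of an aryl aldehyde).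
- Forward: the side chain is built on 4-bromo-2,5-dimethoxybenzaldehyde (future ring B), the arene is oxidised to the bromoquinone, ring A is closed by cycloaddition, then HBr loss, Alder–Rickert aromatisation and desilylation follow.
- The only stereocentre, C1' (S), is set by a chiral phosphoric acid-catalysed allylboration and is not touched afterwards; the four sp3 centres of the cycloadduct are all erased.

Key step: step 6

Remark: ring A is the dihydroxy benzenoid ring and ring B the quinone ring; the two naphthazarin tautomers interconvert freely, so the side chain is drawn on the quinone ring as in the target, and 4-bromo-2,5-dimethoxybenzaldehyde is taken as a catalogue compound.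

**Step 1**
Reactants: 1 4-bromo-2,5-dimethoxybenzaldehyde; 2 allylboronic acid pinacol ester
Product: 4 (S)-1-(4-bromo-2,5-dimethoxyphenyl)but-3-en-1-ol, via O-pinacolboryl ether 3 (not isolated)
Conditions: (S)-TRIP phosphoric acid [(S)-3,3'-bis(2,4,6-triisopropylphenyl)-1,1'-binaphthyl-2,2'-diyl hydrogen phosphate] (5 mol %), toluene, −30 °C; aq. NaHCO3 work-up
Reagents that add atoms: none
Why: Chiral phosphoric acid-catalysed allylboration runs through a chair-like six-membered transition state with the acid hydrogen-bonded to a boronate oxygen; the (S)-acid, mirror image of the one known to give (R)-carbinols from aryl aldehydes, should deliver allyl to the Si face and set C1' as (S), and aqueous work-up cleaves borate 3.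

**Step 2**
Reactants: 4 (S)-1-(4-bromo-2,5-dimethoxyphenyl)but-3-en-1-ol; 5 2-methylbut-2-ene
Product: 6 (S)-1-(4-bromo-2,5-dimethoxyphenyl)-4-methylpent-3-en-1-ol
Conditions: 5 (excess), second-generation Grubbs catalyst RuCl2(=CHPh)(PCy3)(H2IMes) (3 mol %), CH2Cl2, 40 °C
Reagents that add atoms: none
Why: Olefin cross-metathesis of the terminal alkene with excess 2-methylbut-2-ene installs the prenyl terminus with loss of propene; the free secondary alcohol and the aryl bromide are tolerated by the ruthenium carbene and C1' is not involved.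

**Step 3**
Reactants: 6 (S)-1-(4-bromo-2,5-dimethoxyphenyl)-4-methylpent-3-en-1-ol
Product: 7 (S)-1-(4-bromo-2,5-dimethoxyphenyl)-4-methylpent-3-en-1-yl 2-methylpropanoate
Conditions: (i-PrCO)2O, DMAP (10 mol %), pyridine, CH2Cl2, 0 °C → rt
Reagents that add atoms: 2-methylpropanoic anhydride, CC(C)C(=O)OC(=O)C(C)C
Why: DMAP-catalysed acylation of a secondary alcohol by an anhydride occurs at oxygen with retention at C1', and the mildly basic medium avoids ionisation of the electron-rich benzylic position.

**Step 4**
Reactants: 7 (S)-1-(4-bromo-2,5-dimethoxyphenyl)-4-methylpent-3-en-1-yl 2-methylpropanoate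
Product: 8 (S)-1-(4-bromo-3,6-dioxocyclohexa-1,4-dien-1-yl)-4-methylpent-3-en-1-yl 2-methylpropanoate
Conditions: (NH4)2Ce(NO3)6 (2.5 equiv), MeCN–H2O, 0 °C, short contact
Reagents that add atoms: water, O
Why: Oxidative demethylation of a para-dimethoxyarene by tetravalent cerium passes through the arene radical cation, water adds at the two ipso carbons and methanol leaves to give the quinone; brief exposure at 0 °C should spare the trisubstituted alkene, the ester and the C–Br bond, and C1' is not involved.

**Step 5**
Reactants: 9 cyclohexane-1,4-dione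
Product: 11 1,4-bis(trimethylsilyloxy)cyclohexa-1,3-diene, via 4-(trimethylsilyloxy)cyclohex-3-en-1-one 10 (not isolated)
Conditions: TMSOTf (2.2 equiv), Et3N (2.5 equiv), Et2O, 0 °C → rt; distilled and used at once
Reagents that add atoms: trimethylsilyl trifluoromethanesulfonate, C[Si](C)(C)OS(=O)(=O)C(F)(F)F
Why: Soft enolisation (O-silylation, then deprotonation by the amine) of both ketones gives the bis-silyl enol ether, the second deprotonation being expected at the doubly activated CH2 between C=O and the first enol ether so that the conjugated 1,3-diene predominates; any 1,4-diene isomer is inert in step 6.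

**Step 6**
Reactants: 8 (S)-1-(4-bromo-3,6-dioxocyclohexa-1,4-dien-1-yl)-4-methylpent-3-en-1-yl 2-methylpropanoate; 11 1,4-bis(trimethylsilyloxy)cyclohexa-1,3-diene
Product: 12 (1'S)-1-[4a-bromo-1,4-dioxo-5,8-bis(trimethylsilyloxy)-1,4,4a,5,8,8a-hexahydro-5,8-ethanonaphthalen-2-yl]-4-methylpent-3-en-1-yl 2-methylpropanoate (diastereomer mixture at C4a, C5, C8, C8a)
Conditions: 11 (1.5 equiv), toluene, 0 °C → rt, dark, Ar; volatiles removed, crude 12 taken on
Reagents that add atoms: none
Why: The electron-rich diene 11 (HOMO raised by two terminal silyloxy groups) adds to the bromine-bearing C=C of quinone 8 in a concerted, suprafacial, normal-demand [4+2] cycloaddition that forms C4a–C5 and C8a–C8. The closest known reaction type is the Diels–Alder addition of 1-oxygenated cyclohexa-1,3-dienes to bromo-1,4-benzoquinones, the first stage of Alder–Rickert naphthoquinone syntheses. Ring A (C4a, C5, C6, C7, C8, C8a) closes as the six-membered carbocycle of a bicyclo[2.2.2]octene by intermolecular cycloaddition, the CH2–CH2 unit of 11 becoming the ethano bridge. The new sp3 centres C4a, C5, C8 and C8a are cis-related by the suprafacial addition, but endo/exo and facial isomers relative to C1' are all accepted because each of these centres becomes sp2 in step 7; C1' lies outside the reacting π-system and is untouched. The selectivity needed is for the C(Br)=CH double bond over the one bearing the side chain: bromine lowers the LUMO at its double bond, the α-branched, inductively donating side chain deactivates and shields the other, and the symmetry of 11 removes any regiochemical question. Neutral, Lewis-acid-free conditions should keep the bridgehead silyl ethers and the ester intact.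

**Step 7**
Reactants: 12 (1'S)-1-[4a-bromo-1,4-dioxo-5,8-bis(trimethylsilyloxy)-1,4,4a,5,8,8a-hexahydro-5,8-ethanonaphthalen-2-yl]-4-methylpent-3-en-1-yl 2-methylpropanoate
Product: 15 isobutyryl alkannin [(S)-1-(5,8-dihydroxy-1,4-dioxo-1,4-dihydronaphthalen-2-yl)-4-methylpent-3-en-1-yl 2-methylpropanoate], via ethano-bridged bicyclic quinone 13 (not isolated), via 5,8-bis(trimethylsilyloxy)naphthoquinone 14 (not isolated)
Conditions: 2,6-lutidine (1.2 equiv), toluene, 0 °C → rt; filter; 110 °C (sealed tube, Ar); then 0.1 M HCl, THF–H2O, 0 °C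
Reagents that add atoms: none
Why: Deprotonation at C8a and E1cB loss of bromide from C4a give quinone 13 without a hydroquinone stage (which could expel the C1' ester through a quinone methide), the bicyclo[2.2.2]octadiene then loses ethylene by thermal retro-Diels–Alder reaction (Alder–Rickert) driven by aromatisation of ring A to give 14, and the aryl silyl ethers peri to the carbonyls hydrolyse in dilute acid; the weak hindered base and the electron-poor quinone ring should leave C1' and its ester alone.

**Compound list**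

1 | 4-bromo-2,5-dimethoxybenzaldehyde | COc1cc(Br)c(OC)cc1C=O | starting material
2 | allylboronic acid pinacol ester | C=CCB1OC(C)(C)C(C)(C)O1 | starting material
3 | (S)-2-{[1-(4-bromo-2,5-dimethoxyphenyl)but-3-en-1-yl]oxy}-4,4,5,5-tetramethyl-1,3,2-dioxaborolane | C=CC[C@H](OB1OC(C)(C)C(C)(C)O1)c1cc(OC)c(Br)cc1OC | intermediate
4 | (S)-1-(4-bromo-2,5-dimethoxyphenyl)but-3-en-1-ol | C=CC[C@H](O)c1cc(OC)c(Br)cc1OC | intermediate
5 | 2-methylbut-2-ene | CC=C(C)C | starting material
6 | (S)-1-(4-bromo-2,5-dimethoxyphenyl)-4-methylpent-3-en-1-ol | CC(C)=CC[C@H](O)c1cc(OC)c(Br)cc1OC | intermediate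
7 | (S)-1-(4-bromo-2,5-dimethoxyphenyl)-4-methylpent-3-en-1-yl 2-methylpropanoate | CC(C)=CC[C@H](OC(=O)C(C)C)c1cc(OC)c(Br)cc1OC | intermediate
8 | (S)-1-(4-bromo-3,6-dioxocyclohexa-1,4-dien-1-yl)-4-methylpent-3-en-1-yl 2-methylpropanoate | CC(C)=CC[C@H](OC(=O)C(C)C)C1=CC(=O)C(Br)=CC1=O | intermediate
9 | cyclohexane-1,4-dione | O=C1CCC(=O)CC1 | starting material
10 | 4-(trimethylsilyloxy)cyclohex-3-en-1-one | O=C1CC=C(O[Si](C)(C)C)CC1 | intermediate
11 | 1,4-bis(trimethylsilyloxy)cyclohexa-1,3-diene | C[Si](C)(C)OC1=CC=C(O[Si](C)(C)C)CC1 | intermediate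
12 | (1'S)-1-[4a-bromo-1,4-dioxo-5,8-bis(trimethylsilyloxy)-1,4,4a,5,8,8a-hexahydro-5,8-ethanonaphthalen-2-yl]-4-methylpent-3-en-1-yl 2-methylpropanoate, diastereomer mixture at the four ring sp3 carbons | CC(C)=CC[C@H](OC(=O)C(C)C)C1=CC(=O)C2(Br)C(C1=O)C1(O[Si](C)(C)C)CCC2(O[Si](C)(C)C)C=C1 | intermediate
13 | (S)-1-[1,4-dioxo-5,8-bis(trimethylsilyloxy)-1,4,5,8-tetrahydro-5,8-ethanonaphthalen-2-yl]-4-methylpent-3-en-1-yl 2-methylpropanoate | CC(C)=CC[C@H](OC(=O)C(C)C)C1=CC(=O)C2=C(C1=O)C1(O[Si](C)(C)C)CCC2(O[Si](C)(C)C)C=C1 | intermediate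
14 | (S)-1-[1,4-dioxo-5,8-bis(trimethylsilyloxy)-1,4-dihydronaphthalen-2-yl]-4-methylpent-3-en-1-yl 2-methylpropanoate | CC(C)=CC[C@H](OC(=O)C(C)C)C1=CC(=O)c2c(O[Si](C)(C)C)ccc(O[Si](C)(C)C)c2C1=O | intermediate
15 | isobutyryl alkannin, (S)-1-(5,8-dihydroxy-1,4-dioxo-1,4-dihydronaphthalen-2-yl)-4-methylpent-3-en-1-yl 2-methylpropanoate | CC(C)=CC[C@H](OC(=O)C(C)C)C1=CC(=O)c2c(O)ccc(O)c2C1=O | target

**Totals**

Total step count: 7. Longest linear sequence: 6 (steps 1–4, 6, 7); step 5 is a one-step side branch.

**Steps most likely to fail**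

Step 6. Electron transfer from the silyloxy diene to the bromoquinone (aromatising the diene), or slow bond formation between the two fully substituted carbons C4a and C5, may outrun the cycloaddition. The fallback sets out from alcohol 6 and returns at bridged quinone 13. Bromine–lithium exchange (n-BuLi, 2.2 equiv, THF, −78 °C) should give lithium (S)-1-(4-lithio-2,5-dimethoxyphenyl)-4-methylpent-3-en-1-olate F1, which is protonated cold with MeOH to (S)-1-(2,5-dimethoxyphenyl)-4-methylpent-3-en-1-ol F2. Acylation as in step 3 gives (S)-1-(2,5-dimethoxyphenyl)-4-methylpent-3-en-1-yl 2-methylpropanoate F3, and oxidation as in step 4 gives the bromine-free quinone (S)-1-(3,6-dioxocyclohexa-1,4-dien-1-yl)-4-methylpent-3-en-1-yl 2-methylpropanoate F4. This less oxidising, unhindered quinone should add diene 11 at its unsubstituted double bond to give the bromine-free ethano-bridged adduct F5. Catalytic Et3N with excess Ag2O in Et2O then enolises F5 to the bridged hydroquinone F6 and oxidises it as it forms, giving 13, which enters the thermal part of step 7.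

Step 7. Ethylene extrusion may demand a temperature at which the C1' ester is eliminated, or C1' epimerises through base- or heat-induced quinone methide tautomerisation. The fallback avoids heat, base and oxidant; it sets out from alcohol 6, carried to the bromine-free quinone F4 as described for step 6, and returns at target 15. F4 is combined in CH2Cl2 at room temperature with 2,5-bis(trimethylsilyloxy)furan F7 (from succinic anhydride, TMSCl, Et3N, ZnCl2), which forms the same C4a–C5 and C8a–C8 bonds and should give the oxa-bridged bis-silyl ketal adduct F8. Dilute HCl in THF opens the bridge to the 4a,8a-dihydronaphthalene-1,4,5,8-tetraone F9, a tautomer of the naphthazarin that enolises to 15.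

Step 4. Over-oxidation of the trisubstituted alkene or solvolysis of the benzylic ester in the acidic cerium medium may erode the quinone. The fallback reorders the sequence so that the prenyl group is introduced after the oxidation; it sets out from allyl alcohol 4 and returns at bromoquinone 8. Acylation as in step 3 gives (S)-1-(4-bromo-2,5-dimethoxyphenyl)but-3-en-1-yl 2-methylpropanoate F10, whose monosubstituted alkene resists tetravalent cerium. Oxidation with (NH4)2Ce(NO3)6 gives (S)-1-(4-bromo-3,6-dioxocyclohexa-1,4-dien-1-yl)but-3-en-1-yl 2-methylpropanoate F11. Cross-metathesis of F11 with 5 (second-generation Grubbs catalyst, CH2Cl2, 40 °C; quinones are tolerated by ruthenium carbenes and the electron-poor ring alkenes do not take part) gives 8.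

**Further compounds**

F1 | step 6 | lithium (S)-1-(4-lithio-2,5-dimethoxyphenyl)-4-methylpent-3-en-1-olate | CC(C)=CC[C@H]([O-])c1cc(OC)c([Li])cc1OC.[Li+]
F2 | step 6 | (S)-1-(2,5-dimethoxyphenyl)-4-methylpent-3-en-1-ol | CC(C)=CC[C@H](O)c1cc(OC)ccc1OC
F3 | step 6 | (S)-1-(2,5-dimethoxyphenyl)-4-methylpent-3-en-1-yl 2-methylpropanoate | CC(C)=CC[C@H](OC(=O)C(C)C)c1cc(OC)ccc1OC
F4 | step 6 | (S)-1-(3,6-dioxocyclohexa-1,4-dien-1-yl)-4-methylpent-3-en-1-yl 2-methylpropanoate | CC(C)=CC[C@H](OC(=O)C(C)C)C1=CC(=O)C=CC1=O
F5 | step 6 | (1'S)-1-[1,4-dioxo-5,8-bis(trimethylsilyloxy)-1,4,4a,5,8,8a-hexahydro-5,8-ethanonaphthalen-2-yl]-4-methylpent-3-en-1-yl 2-methylpropanoate, diastereomer mixture | CC(C)=CC[C@H](OC(=O)C(C)C)C1=CC(=O)C2C(C1=O)C1(O[Si](C)(C)C)CCC2(O[Si](C)(C)C)C=C1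
F6 | step 6 | (S)-1-[1,4-dihydroxy-5,8-bis(trimethylsilyloxy)-5,8-dihydro-5,8-ethanonaphthalen-2-yl]-4-methylpent-3-en-1-yl 2-methylpropanoate | CC(C)=CC[C@H](OC(=O)C(C)C)c1cc(O)c2c(c1O)C1(O[Si](C)(C)C)CCC2(O[Si](C)(C)C)C=C1
F7 | step 7 | 2,5-bis(trimethylsilyloxy)furan | C[Si](C)(C)Oc1ccc(O[Si](C)(C)C)o1
F8 | step 7 | (1'S)-1-[1,4-dioxo-5,8-bis(trimethylsilyloxy)-1,4,4a,5,8,8a-hexahydro-5,8-epoxynaphthalen-2-yl]-4-methylpent-3-en-1-yl 2-methylpropanoate, diastereomer mixture | CC(C)=CC[C@H](OC(=O)C(C)C)C1=CC(=O)C2C(C1=O)C1(O[Si](C)(C)C)C=CC2(O[Si](C)(C)C)O1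
F9 | step 7 | (1'S)-1-(1,4,5,8-tetraoxo-1,4,4a,5,8,8a-hexahydronaphthalen-2-yl)-4-methylpent-3-en-1-yl 2-methylpropanoate | CC(C)=CC[C@H](OC(=O)C(C)C)C1=CC(=O)C2C(C1=O)C(=O)C=CC2=O
F10 | step 4 | (S)-1-(4-bromo-2,5-dimethoxyphenyl)but-3-en-1-yl 2-methylpropanoate | C=CC[C@H](OC(=O)C(C)C)c1cc(OC)c(Br)cc1OC
F11 | step 4 | (S)-1-(4-bromo-3,6-dioxocyclohexa-1,4-dien-1-yl)but-3-en-1-yl 2-methylpropanoate | C=CC[C@H](OC(=O)C(C)C)C1=CC(=O)C(Br)=CC1=O
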